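**Retrosynthetic overview**
1. Target 23 ⇐ enal 22 (aldehyde reduction) ⇐ triene 20 + methacrolein 21 (cross-metathesis, C20=C21) ⇐ ketone 19 (Wittig at C1).
2. Key step: 19 ⇐ angular selenide 18. The C15 radical closes 3-exo onto C5 and the C5–C14 bond then opens (radical 1,2-vinyl shift), which inserts C15 into the bond shared by rings D and E.
3. 18 ⇐ enol triflate 16 (intramolecular Negishi, C5–C6, ring E) ⇐ dione 15 ⇐ allylic carbonate 11 + selenide dione 14 (Pd allylic alkylation, C13–C14).
4. 11 ⇐ enone 9 (MeLi) ⇐ aldehyde 4 + vinyl ketone 7 (organocatalytic Michael/aldol, ring A, C12); 4 ⇐ asymmetric conjugate addition (C16).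
5. Ring order: A, then D (brought in as cyclohexane-1,3-dione), then E, then B and C together in the radical step.

Assumption: working locants are C1 (carries the exocyclic =CH2), C2, C3, C4=C5, C6, C7, C8=C9(CH3), C10, C11, C12, C13, C14, bridging C15, side chain C16(CH3)–C18–C19–C20=C21(CH3)–C23–OH; the SMILES is read as 12S,13R,14S,16S with a 20E olefin; but-3-enylmagnesium bromide is bought as its THF solution.

Ring A = cyclohexene C8–C13; rings B and C = the two seven-membered rings of the target; rings D and E = the six-membered precursors of C and B.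

**Step 1**
Reactants: 1 but-3-enylmagnesium bromide; 2 methyl (E)-but-2-enoate
Product: 3 methyl (3S)-3-methylhept-6-enoate
Conditions: CuBr·SMe2 (5 mol%), Josiphos ligand (6 mol%, antipode giving 3S), t-BuOMe, −75 °C; then 1 M HCl
Reagents that add atoms: none
Why: Copper-catalysed asymmetric conjugate addition of a Grignard reagent to an (E)-enoate; the chiral diphosphine–copper complex selects the enoate face and sets C16.

**Step 2**
Reactants: 3 methyl (3S)-3-methylhept-6-enoate
Product: 4 (3S)-3-methylhept-6-enal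
Conditions: i-Bu2AlH (1.05 equiv), CH2Cl2, −78 °C; then aq. Rochelle salt
Reagents that add atoms: none
Why: Partial ester reduction stops at the aluminium hemiacetal at −78 °C and gives the aldehyde on work-up; the β-stereocentre is untouched.

**Step 3**
Reactants: 5 4-chlorobutanoyl chloride; 6 ethenyl(trimethyl)silane
Product: 7 6-chlorohex-1-en-3-one
Conditions: AlCl3, CH2Cl2, −20 → 0 °C
Reagents that add atoms: none
Why: Friedel–Crafts ipso-acylation of a vinylsilane (β-silyl cation, loss of Me3SiCl) gives the vinyl ketone regiospecifically.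

**Step 4**
Reactants: 4 (3S)-3-methylhept-6-enal; 7 6-chlorohex-1-en-3-one
Product: 9 (4S)-2-(2-chloroethyl)-4-[(2S)-hex-5-en-2-yl]cyclohex-2-en-1-one, via keto-aldehyde 8 (not isolated)
Conditions: (S)-α,α-diphenylprolinol trimethylsilyl ether (10 mol%), ethyl 3,4-dihydroxybenzoate (20 mol%), neat, 4 °C; then LiOH (0.2 equiv), i-PrOH, 0 °C
Reagents that add atoms: none
Why: Enamine-catalysed Michael addition of the aldehyde to the vinyl ketone sets C12 under catalyst control (attack on the enamine face remote from the CPh2OSiMe3 group), and the 1,5-keto-aldehyde closes by intramolecular aldol condensation (Robinson-type) through its only six-membered mode.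

**Step 5**
Reactants: 9 (4S)-2-(2-chloroethyl)-4-[(2S)-hex-5-en-2-yl]cyclohex-2-en-1-one
Product: 11 methyl (1R,4S)-2-(2-chloroethyl)-4-[(2S)-hex-5-en-2-yl]-1-methylcyclohex-2-en-1-yl carbonate, via lithium alkoxide 10 (not isolated)
Conditions: MeLi, THF, −78 °C; then ClCO2Me, −78 → 0 °C
Reagents that add atoms: methyllithium, [Li]C; methyl chloroformate, COC(=O)Cl
Why: 1,2-Addition of MeLi along the axial trajectory puts oxygen trans to the C12 side chain (expected about 3:1; the minor epimer is carried along because both ionise to the same allyl system in step 7), and O-acylation gives the tertiary allylic carbonate.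

**Step 6**
Reactants: 12 cyclohexane-1,3-dione; 13 formaldehyde (as paraformaldehyde)
Product: 14 2-[(phenylselanyl)methyl]cyclohexane-1,3-dione
Conditions: (CH2O)n, PhSeH, L-proline (10 mol%), CH2Cl2, 25 °C, Ar
Reagents that add atoms: benzeneselenol, [SeH]c1ccccc1
Why: Proposed new method: Knoevenagel condensation of the dione with formaldehyde gives the 2-methylidene dione, which the soft selenol traps at once by conjugate addition; the closest known reaction is the same three-component coupling with thiophenol.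

**Step 7**
Reactants: 11 methyl (1R,4S)-2-(2-chloroethyl)-4-[(2S)-hex-5-en-2-yl]-1-methylcyclohex-2-en-1-yl carbonate; 14 2-[(phenylselanyl)methyl]cyclohexane-1,3-dione
Product: 15 2-{(1S,6S)-2-(2-chloroethyl)-6-[(2S)-hex-5-en-2-yl]-3-methylcyclohex-2-en-1-yl}-2-[(phenylselanyl)methyl]cyclohexane-1,3-dione
Conditions: Pd2(dba)3 (2.5 mol%), PPh3 (12 mol%), THF, 40 °C
Reagents that add atoms: none
Why: Tsuji–Trost allylic alkylation: the η3-allyl palladium complex spans C13–C8–C9, and the soft dione enolate attacks the less substituted terminus C13 anti to palladium (net retention) and anti to the C12 side chain, which sets C13 trans to C12, creates quaternary C14 and leaves the tetrasubstituted C8=C9 olefin.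

**Step 8**
Reactants: 15 the dione of step 7
Product: 16 6-{(1S,6S)-2-(2-chloroethyl)-6-[(2S)-hex-5-en-2-yl]-3-methylcyclohex-2-en-1-yl}-5-oxo-6-[(phenylselanyl)methyl]cyclohex-1-en-1-yl trifluoromethanesulfonate (both epimers at the quaternary carbon)
Conditions: KN(SiMe3)2 (1.05 equiv), THF, −78 °C; PhNTf2, −78 → 0 °C
Reagents that add atoms: N-phenylbis(trifluoromethanesulfonimide), FC(F)(F)S(=O)(=O)N(c1ccccc1)S(=O)(=O)C(F)(F)F
Why: Kinetic enolisation of one of the two equivalent ketones and O-triflation fixes the future C4=C5 olefin, since quaternary C14 allows no other enol; both C14 epimers are used because this centre becomes planar in step 10.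

**Step 9**
Reactants: 16 the enol triflate of step 8
Product: 18 (4bS,5S)-5-[(2S)-hex-5-en-2-yl]-8-methyl-4a-[(phenylselanyl)methyl]-3,4a,4b,5,6,7,9,10-octahydrophenanthren-4(2H)-one (both epimers at C4a), via alkylzinc chloride 17 (not isolated)
Conditions: Zn dust, I2 (5 mol%), Bu4NI (20 mol%), DMA, 80 °C; then Pd(PPh3)4 (5 mol%), 60 °C
Reagents that add atoms: none
Why: Iodide-assisted zinc insertion into the primary chloride followed by intramolecular Negishi coupling with the vinyl triflate closes six-membered ring E at C5–C6; ketone, selenide and olefins are inert to the alkylzinc, and no stereocentre is formed.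

**Step 10**
Reactants: 18 the tricyclic selenide ketone of step 9
Product: 19 (1S,2R,3S)-3-[(2S)-hex-5-en-2-yl]-6-methyltricyclo[8.4.1.0(2,7)]pentadeca-6,10-dien-14-one
Conditions: Bu3SnH (1.3 equiv, syringe pump, 8 h), AIBN (0.2 equiv), PhH (0.005 M), 80 °C; then DBU (0.2 equiv), 25 °C
Reagents that add atoms: none
Why: Proposed new method: the primary C15 radical freed from the selenide adds 3-exo to C5 (forming the key C15–C5 bond) and the cyclopropylcarbinyl radical reopens by C5–C14 cleavage to the tertiary α-keto radical at C14, a Dowd–Beckwith-type ring expansion by 1,2-vinyl shift (vinyl migrates roughly fifty-fold faster than acyl in 2,2-disubstituted ethyl radicals) that turns both six-membered rings into the bicyclo[4.4.1]undecene with the bridgehead C4=C5 olefin; tin hydride transfers hydrogen to the outer face of C14 with ring A turned away from the four-carbon bridge (14S), and DBU equilibrates this α-keto centre to the same, more stable epimer.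

**Step 11**
Reactants: 19 the bridged ketone of step 10
Product: 20 (1S,2R,3S)-3-[(2S)-hex-5-en-2-yl]-6-methyl-14-methylidenetricyclo[8.4.1.0(2,7)]pentadeca-6,10-diene
Conditions: Ph3PCH3Br, KOt-Bu, THF, 0 → 50 °C
Reagents that add atoms: methyltriphenylphosphonium bromide, C[P+](c1ccccc1)(c1ccccc1)c1ccccc1.[Br-]
Why: Wittig methylenation of the ketone installs the exocyclic olefin; C14 is already at its thermodynamic configuration, so the basic ylide cannot erode it.

**Step 12**
Reactants: 20 the triene of step 11; 21 2-methylprop-2-enal (methacrolein, 10 equiv)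
Product: 22 (2E,6S)-2-methyl-6-[(1S,2R,3S)-6-methyl-14-methylidenetricyclo[8.4.1.0(2,7)]pentadeca-6,10-dien-3-yl]hept-2-enal
Conditions: second-generation Hoveyda–Grubbs catalyst (5 mol%), CH2Cl2, 40 °C
Reagents that add atoms: none
Why: Olefin cross-metathesis of the monosubstituted terminal alkene with methacrolein gives the trisubstituted enal with high E selectivity; the hindered 1,1-disubstituted, bridgehead trisubstituted and tetrasubstituted olefins are expected to be spectators.

**Step 13**
Reactants: 22 the enal of step 12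
Product: 23 (2E,6S)-2-methyl-6-[(1S,2R,3S)-6-methyl-14-methylidenetricyclo[8.4.1.0(2,7)]pentadeca-6,10-dien-3-yl]hept-2-en-1-ol
Conditions: NaBH4, CeCl3·7H2O, MeOH, −20 °C
Reagents that add atoms: none
Why: Luche 1,2-reduction of the enal gives the allylic alcohol with the E geometry retained.

**Compound list**
1 | but-3-enylmagnesium bromide | C=CCC[Mg]Br | starting material
2 | methyl (E)-but-2-enoate | C/C=C/C(=O)OC | starting material
3 | methyl (3S)-3-methylhept-6-enoate | COC(=O)C[C@@H](C)CCC=C | intermediate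
4 | (3S)-3-methylhept-6-enal | O=CC[C@@H](C)CCC=C | intermediate
5 | 4-chlorobutanoyl chloride | O=C(Cl)CCCCl | starting material
6 | ethenyl(trimethyl)silane | C=C[Si](C)(C)C | starting material
7 | 6-chlorohex-1-en-3-one | C=CC(=O)CCCCl | intermediate
8 | (2S)-8-chloro-2-[(2S)-hex-5-en-2-yl]-5-oxooctanal | ClCCCC(=O)CC[C@@H]([C@@H](C)CCC=C)C=O | intermediate
9 | (4S)-2-(2-chloroethyl)-4-[(2S)-hex-5-en-2-yl]cyclohex-2-en-1-one | O=C1CC[C@@H]([C@@H](C)CCC=C)C=C1CCCl | intermediate
10 | lithium (1R,4S)-2-(2-chloroethyl)-4-[(2S)-hex-5-en-2-yl]-1-methylcyclohex-2-en-1-olate | [Li+].[O-][C@]1(C)CC[C@@H]([C@@H](C)CCC=C)C=C1CCCl | intermediate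
11 | methyl (1R,4S)-2-(2-chloroethyl)-4-[(2S)-hex-5-en-2-yl]-1-methylcyclohex-2-en-1-yl carbonate | COC(=O)O[C@]1(C)CC[C@@H]([C@@H](C)CCC=C)C=C1CCCl | intermediate
12 | cyclohexane-1,3-dione | O=C1CCCC(=O)C1 | starting material
13 | formaldehyde (used as paraformaldehyde) | C=O | starting material
14 | 2-[(phenylselanyl)methyl]cyclohexane-1,3-dione | O=C1CCCC(=O)C1C[Se]c2ccccc2 | intermediate
15 | 2-{(1S,6S)-2-(2-chloroethyl)-6-[(2S)-hex-5-en-2-yl]-3-methylcyclohex-2-en-1-yl}-2-[(phenylselanyl)methyl]cyclohexane-1,3-dione | ClCCC1=C(C)CC[C@@H]([C@@H](C)CCC=C)[C@@H]1C2(C[Se]c3ccccc3)C(=O)CCCC2=O | intermediate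
16 | 6-{(1S,6S)-2-(2-chloroethyl)-6-[(2S)-hex-5-en-2-yl]-3-methylcyclohex-2-en-1-yl}-5-oxo-6-[(phenylselanyl)methyl]cyclohex-1-en-1-yl trifluoromethanesulfonate, both epimers at the quaternary carbon | ClCCC1=C(C)CC[C@@H]([C@@H](C)CCC=C)[C@@H]1C2(C[Se]c3ccccc3)C(=O)CCC=C2OS(=O)(=O)C(F)(F)F | intermediate
17 | alkylzinc chloride of 16 (CH2CH2ZnCl in place of CH2CH2Cl) | Cl[Zn]CCC1=C(C)CC[C@@H]([C@@H](C)CCC=C)[C@@H]1C2(C[Se]c3ccccc3)C(=O)CCC=C2OS(=O)(=O)C(F)(F)F | intermediate
18 | (4bS,5S)-5-[(2S)-hex-5-en-2-yl]-8-methyl-4a-[(phenylselanyl)methyl]-3,4a,4b,5,6,7,9,10-octahydrophenanthren-4(2H)-one, both epimers at C4a | O=C1CCC=C2CCC3=C(C)CC[C@@H]([C@@H](C)CCC=C)[C@@H]3C12C[Se]c4ccccc4 | intermediate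
19 | (1S,2R,3S)-3-[(2S)-hex-5-en-2-yl]-6-methyltricyclo[8.4.1.0(2,7)]pentadeca-6,10-dien-14-one | O=C1CCC=C2CCC3=C(C)CC[C@@H]([C@@H](C)CCC=C)[C@@H]3[C@@H]1C2 | intermediate
20 | (1S,2R,3S)-3-[(2S)-hex-5-en-2-yl]-6-methyl-14-methylidenetricyclo[8.4.1.0(2,7)]pentadeca-6,10-diene | C=C1CCC=C2CCC3=C(C)CC[C@@H]([C@@H](C)CCC=C)[C@@H]3[C@@H]1C2 | intermediate
21 | 2-methylprop-2-enal (methacrolein) | CC(=C)C=O | starting material
22 | (2E,6S)-2-methyl-6-[(1S,2R,3S)-6-methyl-14-methylidenetricyclo[8.4.1.0(2,7)]pentadeca-6,10-dien-3-yl]hept-2-enal | C=C1CCC=C2CCC3=C(C)CC[C@@H]([C@@H](C)CC/C=C(\C)C=O)[C@@H]3[C@@H]1C2 | intermediate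
23 | (2E,6S)-2-methyl-6-[(1S,2R,3S)-6-methyl-14-methylidenetricyclo[8.4.1.0(2,7)]pentadeca-6,10-dien-3-yl]hept-2-en-1-ol | C=C1CCC=C2CCC3=C(C)CC[C@@H]([C@@H](C)CC/C=C(\C)CO)[C@@H]3[C@@H]1C2 | target

**Step count**
Total: 13 steps. Longest linear sequence: 11 steps (1, 2, 4, 5, 7, 8, 9, 10, 11, 12, 13); steps 3 and 6 are one-step branches.

**Three steps most likely to fail**

Step 10 (radical ring expansion). The risks are acyl instead of vinyl migration (giving a fused cycloheptanone), direct reduction of the C15 radical to an angular methyl group, and the wrong C14 epimer. The fallback sets out from 18 and comes back at 19. Ketone 18 is first reduced (NaBH4, MeOH) to (4bS,5S)-5-[(2S)-hex-5-en-2-yl]-8-methyl-4a-[(phenylselanyl)methyl]-2,3,4,4a,4b,5,6,7,9,10-decahydrophenanthren-4-ol F2, which has no carbonyl group that could migrate. The same C15 radical is then generated with the slower hydrogen donor (Me3Si)3SiH/AIBN at high dilution, so that only the vinyl shift is open, giving (2R,3S)-3-[(2S)-hex-5-en-2-yl]-6-methyltricyclo[8.4.1.0(2,7)]pentadeca-6,10-dien-14-ol F3 as a mixture at C1 and C14. Dess–Martin oxidation followed by DBU equilibration of C14 returns to 19.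

Step 7 (allylic alkylation forming the quaternary–tertiary C13–C14 bond). The risks are slow attack of the bulky nucleophile, β-hydride elimination of the allyl complex to dienes, and retro-Michael loss of selenolate from 14. The fallback sets out from 11 and 12 and comes back at 15. Under the same palladium catalysis, carbonate 11 is coupled with the small, more acidic cyclohexane-1,3-dione 12 to give 2-{(1R,6S)-2-(2-chloroethyl)-6-[(2S)-hex-5-en-2-yl]-3-methylcyclohex-2-en-1-yl}cyclohexane-1,3-dione F1. The quaternary centre is then built in a separate step by C-alkylation of F1 with chloromethyl phenyl selenide (NaH, DMF, 0 °C), which gives 15.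

Step 12 (cross-metathesis in the presence of the exocyclic methylene). The risk is that the 1,1-disubstituted olefin of 20 takes part. The fallback sets out from 19 and comes back at 23 by changing the order of events. Ketone 19, which has no 1,1-disubstituted olefin, undergoes the metathesis with 21 to give (2E,6S)-2-methyl-6-[(1S,2R,3S)-6-methyl-14-oxotricyclo[8.4.1.0(2,7)]pentadeca-6,10-dien-3-yl]hept-2-enal F4. NaBH4 at −78 °C reduces only the aldehyde and gives (1S,2R,3S)-3-[(2S,5E)-7-hydroxy-6-methylhept-5-en-2-yl]-6-methyltricyclo[8.4.1.0(2,7)]pentadeca-6,10-dien-14-one F5. Methylenation of the ketone with excess Ph3P=CH2 then gives 23.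

**Further compounds**
F1 | step 7 | 2-{(1R,6S)-2-(2-chloroethyl)-6-[(2S)-hex-5-en-2-yl]-3-methylcyclohex-2-en-1-yl}cyclohexane-1,3-dione | ClCCC1=C(C)CC[C@@H]([C@@H](C)CCC=C)[C@@H]1C2C(=O)CCCC2=O
F2 | step 10 | (4bS,5S)-5-[(2S)-hex-5-en-2-yl]-8-methyl-4a-[(phenylselanyl)methyl]-2,3,4,4a,4b,5,6,7,9,10-decahydrophenanthren-4-ol, epimers at C4 and C4a | OC1CCC=C2CCC3=C(C)CC[C@@H]([C@@H](C)CCC=C)[C@@H]3C12C[Se]c4ccccc4
F3 | step 10 | (2R,3S)-3-[(2S)-hex-5-en-2-yl]-6-methyltricyclo[8.4.1.0(2,7)]pentadeca-6,10-dien-14-ol, epimers at C1 and C14 | OC1CCC=C2CCC3=C(C)CC[C@@H]([C@@H](C)CCC=C)[C@@H]3C1C2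
F4 | step 12 | (2E,6S)-2-methyl-6-[(1S,2R,3S)-6-methyl-14-oxotricyclo[8.4.1.0(2,7)]pentadeca-6,10-dien-3-yl]hept-2-enal | O=C1CCC=C2CCC3=C(C)CC[C@@H]([C@@H](C)CC/C=C(\C)C=O)[C@@H]3[C@@H]1C2
F5 | step 12 | (1S,2R,3S)-3-[(2S,5E)-7-hydroxy-6-methylhept-5-en-2-yl]-6-methyltricyclo[8.4.1.0(2,7)]pentadeca-6,10-dien-14-one | O=C1CCC=C2CCC3=C(C)CC[C@@H]([C@@H](C)CC/C=C(\C)CO)[C@@H]3[C@@H]1C2
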